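Assumption: the target has no stereocentre and no stereogenic double bond, so "the single enantiomer given" is read as the one achiral compound drawn.

## Retrosynthetic overview

- The furan ring is formed last, by cyclodehydration of a 2-hydroxybenzyl aryl ketone; both benzene rings are bought, and the three phenols stay as TIPS ethers until a final fluoride step.
- The ketone comes from a β-keto allyl ester (Pd deallylation and decarboxylation), which comes from the key intermolecular aldol addition of an arylacetate lithium enolate to an aryl aldehyde, then oxidation. This aldol makes the future C2–C3 bond of the benzofuran.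
- The arylacetate comes from 2,4,6-trihydroxybenzaldehyde: bis-silylation, O-prenylation, aromatic Claisen rearrangement (this sets the 1,1-dimethylallyl group and frees only the future furan oxygen), O-allylation, and one-carbon homologation.
- The aldehyde comes from 3,5-dimethoxybenzoyl chloride: diethylamide, mono-demethylation, silylation, amide/OMe-directed ortho-lithiation and prenylation, then Schwartz reduction.

## Route

Step 1
Reactants: 1 2,4,6-trihydroxybenzaldehyde; 2 triisopropylsilyl chloride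
Product: 3 2-hydroxy-4,6-bis(triisopropylsilyloxy)benzaldehyde
Conditions: TIPSCl (2.1 equiv), imidazole (4.5 equiv), DMF, 0 °C to rt
Reagents that add atoms: triisopropylsilyl chloride (2), CC(C)[Si](Cl)(C(C)C)C(C)C
Why: Silylation of the phenols (substitution at silicon) takes the 4-OH and one ortho-OH, while the last ortho-OH is held in the hydrogen bond to the formyl group and stays free.

Step 2
Reactants: 3 2-hydroxy-4,6-bis(triisopropylsilyloxy)benzaldehyde; 4 3-methylbut-2-en-1-ol
Product: 5 2-[(3-methylbut-2-en-1-yl)oxy]-4,6-bis(triisopropylsilyloxy)benzaldehyde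
Conditions: PPh3, DIAD, THF, 0 °C to rt
Reagents that add atoms: 3-methylbut-2-en-1-ol (4), CC(C)=CCO
Why: Mitsunobu etherification alkylates the acidic, hydrogen-bonded phenol at the primary carbon of prenol under neutral conditions that spare the aryl silyl ethers.

Step 3
Reactants: 5 2-[(3-methylbut-2-en-1-yl)oxy]-4,6-bis(triisopropylsilyloxy)benzaldehyde
Product: 7 2-hydroxy-3-(2-methylbut-3-en-2-yl)-4,6-bis(triisopropylsilyloxy)benzaldehyde, via ortho-dienone 6 (not isolated)
Conditions: Eu(fod)3 (10 mol %), CHCl3, 60 °C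
Reagents that add atoms: none
Why: The chelation-accelerated aromatic Claisen ([3,3]) rearrangement can deliver the inverted 1,1-dimethylallyl group only to the one free ortho carbon (the other carries CHO), and the dienone tautomerises to the phenol; the low temperature holds back a Cope shift to C5, which sits between two OTIPS groups.

Step 4
Reactants: 7 2-hydroxy-3-(2-methylbut-3-en-2-yl)-4,6-bis(triisopropylsilyloxy)benzaldehyde; 8 allyl bromide
Product: 9 3-(2-methylbut-3-en-2-yl)-2-(prop-2-en-1-yloxy)-4,6-bis(triisopropylsilyloxy)benzaldehyde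
Conditions: allyl bromide (2 equiv), K2CO3, acetone, reflux
Reagents that add atoms: allyl bromide (8), C=CCBr
Why: Williamson ether synthesis on the salicylaldehyde phenoxide with a small, reactive halide; the allyl group marks this oxygen as the later furan oxygen.

Step 5
Reactants: 9 3-(2-methylbut-3-en-2-yl)-2-(prop-2-en-1-yloxy)-4,6-bis(triisopropylsilyloxy)benzaldehyde; 10 (methoxymethyl)triphenylphosphonium chloride
Product: 11 1-(2-methoxyethenyl)-3-(2-methylbut-3-en-2-yl)-2-(prop-2-en-1-yloxy)-4,6-bis(triisopropylsilyloxy)benzene (E/Z mixture)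
Conditions: 10 (1.5 equiv), KHMDS (1.4 equiv), THF, 0 °C; then 9, 0 °C to rt
Reagents that add atoms: (methoxymethyl)triphenylphosphonium chloride (10), COC[P+](c1ccccc1)(c1ccccc1)c1ccccc1.[Cl-]
Why: Wittig reaction with the unstabilised methoxymethylene ylide gives the enol ether one-carbon homologue; its E/Z ratio is irrelevant because both isomers hydrolyse to the same aldehyde.

Step 6
Reactants: 11 1-(2-methoxyethenyl)-3-(2-methylbut-3-en-2-yl)-2-(prop-2-en-1-yloxy)-4,6-bis(triisopropylsilyloxy)benzene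
Product: 12 2-[3-(2-methylbut-3-en-2-yl)-2-(prop-2-en-1-yloxy)-4,6-bis(triisopropylsilyloxy)phenyl]acetaldehyde
Conditions: 2 M aq. HCl/THF (1:4), 45 °C; used crude
Reagents that add atoms: water, O
Why: Acid-catalysed enol ether hydrolysis (C-protonation, hemiacetal collapse) is much faster than cleavage of aryl TIPS ethers or the allyl ether.

Step 7
Reactants: 12 2-[3-(2-methylbut-3-en-2-yl)-2-(prop-2-en-1-yloxy)-4,6-bis(triisopropylsilyloxy)phenyl]acetaldehyde
Product: 13 2-[3-(2-methylbut-3-en-2-yl)-2-(prop-2-en-1-yloxy)-4,6-bis(triisopropylsilyloxy)phenyl]acetic acid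
Conditions: NaClO2, NaH2PO4, 2-methyl-2-butene (20 equiv), t-BuOH/H2O, 0 °C to rt
Reagents that add atoms: sodium chlorite, [Na+].[O-]Cl=O
Why: Pinnick oxidation takes the aldehyde to the acid, and the large excess of 2-methyl-2-butene scavenges HOCl so that the vinyl and allyl groups are untouched.

Step 8
Reactants: 13 2-[3-(2-methylbut-3-en-2-yl)-2-(prop-2-en-1-yloxy)-4,6-bis(triisopropylsilyloxy)phenyl]acetic acid; 14 allyl alcohol
Product: 15 prop-2-en-1-yl 2-[3-(2-methylbut-3-en-2-yl)-2-(prop-2-en-1-yloxy)-4,6-bis(triisopropylsilyloxy)phenyl]acetate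
Conditions: DCC, DMAP (10 mol %), allyl alcohol, CH2Cl2, 0 °C to rt
Reagents that add atoms: allyl alcohol (14), C=CCO
Why: Steglich esterification under neutral conditions gives the allyl ester, which later allows decarboxylation with Pd(0) at room temperature.

Step 9
Reactants: 16 3,5-dimethoxybenzoyl chloride; 17 diethylamine
Product: 18 N,N-diethyl-3,5-dimethoxybenzamide
Conditions: Et2NH (1.1 equiv), Et3N (1.2 equiv), CH2Cl2, 0 °C to rt
Reagents that add atoms: diethylamine (17), CCNCC
Why: N-acylation of the amine by the acid chloride installs the tertiary amide, the strongest ortho-directing group for the later metalation.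

Step 10
Reactants: 18 N,N-diethyl-3,5-dimethoxybenzamide
Product: 19 N,N-diethyl-3-hydroxy-5-methoxybenzamide
Conditions: NaSEt (2.5 equiv), DMF, 120 °C; then 1 M HCl work-up
Reagents that add atoms: none
Why: SN2 O-demethylation by thiolate stops after one methyl group, because the phenoxide formed makes loss of the second phenoxide (a dianion) unfavourable.

Step 11
Reactants: 19 N,N-diethyl-3-hydroxy-5-methoxybenzamide; 2 triisopropylsilyl chloride
Product: 20 N,N-diethyl-3-methoxy-5-(triisopropylsilyloxy)benzamide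
Conditions: TIPSCl (1.2 equiv), imidazole, DMF, rt
Reagents that add atoms: triisopropylsilyl chloride (2), CC(C)[Si](Cl)(C(C)C)C(C)C
Why: Silylation of the phenol gives a bulky, non-directing OTIPS group that blocks metalation at its two ortho positions.

Step 12
Reactants: 20 N,N-diethyl-3-methoxy-5-(triisopropylsilyloxy)benzamide; 21 prenyl bromide
Product: 24 N,N-diethyl-3-methoxy-2-(3-methylbut-2-en-1-yl)-5-(triisopropylsilyloxy)benzamide, via aryllithium 22 (not isolated), via arylcopper 23 (not isolated)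
Conditions: s-BuLi (1.2 equiv), TMEDA, THF, −78 °C; CuBr·SMe2 (1.2 equiv), −78 to −40 °C; prenyl bromide, to 0 °C
Reagents that add atoms: prenyl bromide (21), CC(C)=CCBr
Why: Directed ortho-metalation occurs at the carbon between the amide and OMe (cooperating directing groups, OTIPS sites blocked), and the arylcopper is alkylated at the primary carbon of prenyl bromide (SN2).

Step 13
Reactants: 24 N,N-diethyl-3-methoxy-2-(3-methylbut-2-en-1-yl)-5-(triisopropylsilyloxy)benzamide
Product: 26 3-methoxy-2-(3-methylbut-2-en-1-yl)-5-(triisopropylsilyloxy)benzaldehyde, via zirconium hemiaminal 25 (not isolated)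
Conditions: Cp2Zr(H)Cl (1.5 equiv), THF, rt, 30 min; aqueous work-up
Reagents that add atoms: none
Why: Schwartz-reagent reduction of the tertiary amide stops at the aldehyde level because the zirconium hemiaminal collapses only on work-up, and the trisubstituted alkene is hydrozirconated far more slowly than the amide is reduced.

Step 14
Reactants: 15 prop-2-en-1-yl 2-[3-(2-methylbut-3-en-2-yl)-2-(prop-2-en-1-yloxy)-4,6-bis(triisopropylsilyloxy)phenyl]acetate; 26 3-methoxy-2-(3-methylbut-2-en-1-yl)-5-(triisopropylsilyloxy)benzaldehyde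
Product: 28 prop-2-en-1-yl 3-hydroxy-3-[3-methoxy-2-(3-methylbut-2-en-1-yl)-5-(triisopropylsilyloxy)phenyl]-2-[3-(2-methylbut-3-en-2-yl)-2-(prop-2-en-1-yloxy)-4,6-bis(triisopropylsilyloxy)phenyl]propanoate (racemic syn/anti mixture), via lithium enolate 27 (not isolated)
Conditions: LDA (1.1 equiv), THF, −78 °C; then 26, −78 °C; AcOH quench at −78 °C
Reagents that add atoms: none
Why: Intermolecular aldol addition of the ester lithium enolate to the non-enolisable aldehyde forms the future C2–C3 bond of the benzofuran; the two new stereocentres form unselectively and are both erased in steps 15 and 16.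

Step 15
Reactants: 28 aldol adduct (β-hydroxy allyl ester)
Product: 29 prop-2-en-1-yl 3-[3-methoxy-2-(3-methylbut-2-en-1-yl)-5-(triisopropylsilyloxy)phenyl]-2-[3-(2-methylbut-3-en-2-yl)-2-(prop-2-en-1-yloxy)-4,6-bis(triisopropylsilyloxy)phenyl]-3-oxopropanoate (racemic)
Conditions: Dess–Martin periodinane (1.3 equiv), CH2Cl2, 0 °C to rt
Reagents that add atoms: none
Why: Dess–Martin oxidation converts the secondary benzylic alcohol to the ketone under near-neutral conditions that leave alkenes, silyl ethers and the electron-rich rings alone.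

Step 16
Reactants: 29 β-keto allyl ester
Product: 31 2-[2-hydroxy-3-(2-methylbut-3-en-2-yl)-4,6-bis(triisopropylsilyloxy)phenyl]-1-[3-methoxy-2-(3-methylbut-2-en-1-yl)-5-(triisopropylsilyloxy)phenyl]ethan-1-one, via β-keto acid 30 (not isolated)
Conditions: Pd(PPh3)4 (5 mol %), morpholine (6 equiv), THF, rt then 40 °C
Reagents that add atoms: none
Why: Tsuji–Trost deallylation cleaves the allyl ester and the allyl aryl ether through π-allyl palladium trapped by morpholine, and the β-keto acid decarboxylates; the only free phenol is then the one next to the 1,1-dimethylallyl group.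

Step 17
Reactants: 31 2-hydroxybenzyl aryl ketone
Product: 33 2-[3-methoxy-2-(3-methylbut-2-en-1-yl)-5-(triisopropylsilyloxy)phenyl]-7-(2-methylbut-3-en-2-yl)-4,6-bis(triisopropylsilyloxy)-1-benzofuran, via cyclic hemiketal 32 (not isolated)
Conditions: PPTS (20 mol %), toluene, 4 Å MS, 80 °C
Reagents that add atoms: none
Why: Acid-catalysed cyclodehydration (hemiketal formation, then loss of water driven by aromatisation of the furan) can use only the single free phenol, so the 7-(1,1-dimethylallyl) isomer is the only one possible.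

Step 18
Reactants: 33 tris-TIPS benzofuran
Product: 34 5-[4,6-dihydroxy-7-(2-methylbut-3-en-2-yl)-1-benzofuran-2-yl]-3-methoxy-4-(3-methylbut-2-en-1-yl)phenol (target)
Conditions: TBAF (3.5 equiv), AcOH (3.5 equiv), THF, 0 °C, under argon
Reagents that add atoms: none
Why: Fluoride-mediated desilylation (Si–F bond formation) frees the three phenols without strong acid, so the prenyl and 1,1-dimethylallyl groups are not cyclised or hydrated and the methyl ether is kept.

## Compound list

1 | 2,4,6-trihydroxybenzaldehyde | O=Cc1c(O)cc(O)cc1O | starting material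
2 | triisopropylsilyl chloride | CC(C)[Si](Cl)(C(C)C)C(C)C | starting material
3 | 2-hydroxy-4,6-bis(triisopropylsilyloxy)benzaldehyde | O=Cc1c(O)cc(O[Si](C(C)C)(C(C)C)C(C)C)cc1O[Si](C(C)C)(C(C)C)C(C)C | intermediate
4 | 3-methylbut-2-en-1-ol (prenol) | CC(C)=CCO | starting material
5 | 2-[(3-methylbut-2-en-1-yl)oxy]-4,6-bis(triisopropylsilyloxy)benzaldehyde | O=Cc1c(OCC=C(C)C)cc(O[Si](C(C)C)(C(C)C)C(C)C)cc1O[Si](C(C)C)(C(C)C)C(C)C | intermediate
6 | 2-formyl-6-(2-methylbut-3-en-2-yl)-3,5-bis(triisopropylsilyloxy)cyclohexa-2,4-dien-1-one (racemic, not isolated) | O=CC1=C(O[Si](C(C)C)(C(C)C)C(C)C)C=C(O[Si](C(C)C)(C(C)C)C(C)C)C(C(C)(C)C=C)C1=O | intermediate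
7 | 2-hydroxy-3-(2-methylbut-3-en-2-yl)-4,6-bis(triisopropylsilyloxy)benzaldehyde | O=Cc1c(O)c(C(C)(C)C=C)c(O[Si](C(C)C)(C(C)C)C(C)C)cc1O[Si](C(C)C)(C(C)C)C(C)C | intermediate
8 | allyl bromide | C=CCBr | starting material
9 | 3-(2-methylbut-3-en-2-yl)-2-(prop-2-en-1-yloxy)-4,6-bis(triisopropylsilyloxy)benzaldehyde | O=Cc1c(OCC=C)c(C(C)(C)C=C)c(O[Si](C(C)C)(C(C)C)C(C)C)cc1O[Si](C(C)C)(C(C)C)C(C)C | intermediate
10 | (methoxymethyl)triphenylphosphonium chloride | COC[P+](c1ccccc1)(c1ccccc1)c1ccccc1.[Cl-] | starting material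
11 | 1-(2-methoxyethenyl)-3-(2-methylbut-3-en-2-yl)-2-(prop-2-en-1-yloxy)-4,6-bis(triisopropylsilyloxy)benzene (E/Z mixture, geometry not drawn) | COC=Cc1c(OCC=C)c(C(C)(C)C=C)c(O[Si](C(C)C)(C(C)C)C(C)C)cc1O[Si](C(C)C)(C(C)C)C(C)C | intermediate
12 | 2-[3-(2-methylbut-3-en-2-yl)-2-(prop-2-en-1-yloxy)-4,6-bis(triisopropylsilyloxy)phenyl]acetaldehyde | O=CCc1c(OCC=C)c(C(C)(C)C=C)c(O[Si](C(C)C)(C(C)C)C(C)C)cc1O[Si](C(C)C)(C(C)C)C(C)C | intermediate
13 | 2-[3-(2-methylbut-3-en-2-yl)-2-(prop-2-en-1-yloxy)-4,6-bis(triisopropylsilyloxy)phenyl]acetic acid | OC(=O)Cc1c(OCC=C)c(C(C)(C)C=C)c(O[Si](C(C)C)(C(C)C)C(C)C)cc1O[Si](C(C)C)(C(C)C)C(C)C | intermediate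
14 | allyl alcohol | C=CCO | starting material
15 | prop-2-en-1-yl 2-[3-(2-methylbut-3-en-2-yl)-2-(prop-2-en-1-yloxy)-4,6-bis(triisopropylsilyloxy)phenyl]acetate | C=CCOC(=O)Cc1c(OCC=C)c(C(C)(C)C=C)c(O[Si](C(C)C)(C(C)C)C(C)C)cc1O[Si](C(C)C)(C(C)C)C(C)C | intermediate
16 | 3,5-dimethoxybenzoyl chloride | COc1cc(OC)cc(C(=O)Cl)c1 | starting material
17 | diethylamine | CCNCC | starting material
18 | N,N-diethyl-3,5-dimethoxybenzamide | CCN(CC)C(=O)c1cc(OC)cc(OC)c1 | intermediate
19 | N,N-diethyl-3-hydroxy-5-methoxybenzamide | CCN(CC)C(=O)c1cc(O)cc(OC)c1 | intermediate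
20 | N,N-diethyl-3-methoxy-5-(triisopropylsilyloxy)benzamide | CCN(CC)C(=O)c1cc(OC)cc(O[Si](C(C)C)(C(C)C)C(C)C)c1 | intermediate
21 | prenyl bromide (1-bromo-3-methylbut-2-ene) | CC(C)=CCBr | starting material
22 | [2-(diethylcarbamoyl)-6-methoxy-4-(triisopropylsilyloxy)phenyl]lithium (not isolated) | CCN(CC)C(=O)c1cc(O[Si](C(C)C)(C(C)C)C(C)C)cc(OC)c1[Li] | intermediate
23 | [2-(diethylcarbamoyl)-6-methoxy-4-(triisopropylsilyloxy)phenyl]copper (not isolated) | CCN(CC)C(=O)c1cc(O[Si](C(C)C)(C(C)C)C(C)C)cc(OC)c1[Cu] | intermediate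
24 | N,N-diethyl-3-methoxy-2-(3-methylbut-2-en-1-yl)-5-(triisopropylsilyloxy)benzamide | CCN(CC)C(=O)c1cc(O[Si](C(C)C)(C(C)C)C(C)C)cc(OC)c1CC=C(C)C | intermediate
25 | chloridobis(cyclopentadienyl)zirconium (diethylamino)[3-methoxy-2-(3-methylbut-2-en-1-yl)-5-(triisopropylsilyloxy)phenyl]methanolate (racemic, not isolated) | CCN(CC)C([O-])c1cc(O[Si](C(C)C)(C(C)C)C(C)C)cc(OC)c1CC=C(C)C.[Zr+4].[Cl-].c1cc[cH-]c1.c1cc[cH-]c1 | intermediate
26 | 3-methoxy-2-(3-methylbut-2-en-1-yl)-5-(triisopropylsilyloxy)benzaldehyde | O=Cc1cc(O[Si](C(C)C)(C(C)C)C(C)C)cc(OC)c1CC=C(C)C | intermediate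
27 | lithium enolate of 15 (enolate geometry not defined, not isolated) | [Li+].[O-]C(OCC=C)=Cc1c(OCC=C)c(C(C)(C)C=C)c(O[Si](C(C)C)(C(C)C)C(C)C)cc1O[Si](C(C)C)(C(C)C)C(C)C | intermediate
28 | prop-2-en-1-yl 3-hydroxy-3-[3-methoxy-2-(3-methylbut-2-en-1-yl)-5-(triisopropylsilyloxy)phenyl]-2-[3-(2-methylbut-3-en-2-yl)-2-(prop-2-en-1-yloxy)-4,6-bis(triisopropylsilyloxy)phenyl]propanoate (racemic syn/anti mixture) | C=CCOC(=O)C(c1c(OCC=C)c(C(C)(C)C=C)c(O[Si](C(C)C)(C(C)C)C(C)C)cc1O[Si](C(C)C)(C(C)C)C(C)C)C(O)c1cc(O[Si](C(C)C)(C(C)C)C(C)C)cc(OC)c1CC=C(C)C | intermediate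
29 | prop-2-en-1-yl 3-[3-methoxy-2-(3-methylbut-2-en-1-yl)-5-(triisopropylsilyloxy)phenyl]-2-[3-(2-methylbut-3-en-2-yl)-2-(prop-2-en-1-yloxy)-4,6-bis(triisopropylsilyloxy)phenyl]-3-oxopropanoate (racemic) | C=CCOC(=O)C(c1c(OCC=C)c(C(C)(C)C=C)c(O[Si](C(C)C)(C(C)C)C(C)C)cc1O[Si](C(C)C)(C(C)C)C(C)C)C(=O)c1cc(O[Si](C(C)C)(C(C)C)C(C)C)cc(OC)c1CC=C(C)C | intermediate
30 | 2-[2-hydroxy-3-(2-methylbut-3-en-2-yl)-4,6-bis(triisopropylsilyloxy)phenyl]-3-[3-methoxy-2-(3-methylbut-2-en-1-yl)-5-(triisopropylsilyloxy)phenyl]-3-oxopropanoic acid (racemic, not isolated) | OC(=O)C(c1c(O)c(C(C)(C)C=C)c(O[Si](C(C)C)(C(C)C)C(C)C)cc1O[Si](C(C)C)(C(C)C)C(C)C)C(=O)c1cc(O[Si](C(C)C)(C(C)C)C(C)C)cc(OC)c1CC=C(C)C | intermediate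
31 | 2-[2-hydroxy-3-(2-methylbut-3-en-2-yl)-4,6-bis(triisopropylsilyloxy)phenyl]-1-[3-methoxy-2-(3-methylbut-2-en-1-yl)-5-(triisopropylsilyloxy)phenyl]ethan-1-one | O=C(Cc1c(O)c(C(C)(C)C=C)c(O[Si](C(C)C)(C(C)C)C(C)C)cc1O[Si](C(C)C)(C(C)C)C(C)C)c1cc(O[Si](C(C)C)(C(C)C)C(C)C)cc(OC)c1CC=C(C)C | intermediate
32 | 2-[3-methoxy-2-(3-methylbut-2-en-1-yl)-5-(triisopropylsilyloxy)phenyl]-7-(2-methylbut-3-en-2-yl)-4,6-bis(triisopropylsilyloxy)-2,3-dihydro-1-benzofuran-2-ol (racemic, not isolated) | OC1(Cc2c(O[Si](C(C)C)(C(C)C)C(C)C)cc(O[Si](C(C)C)(C(C)C)C(C)C)c(C(C)(C)C=C)c2O1)c1cc(O[Si](C(C)C)(C(C)C)C(C)C)cc(OC)c1CC=C(C)C | intermediate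
33 | 2-[3-methoxy-2-(3-methylbut-2-en-1-yl)-5-(triisopropylsilyloxy)phenyl]-7-(2-methylbut-3-en-2-yl)-4,6-bis(triisopropylsilyloxy)-1-benzofuran | C=CC(C)(C)c1c(O[Si](C(C)C)(C(C)C)C(C)C)cc(O[Si](C(C)C)(C(C)C)C(C)C)c2cc(-c3cc(O[Si](C(C)C)(C(C)C)C(C)C)cc(OC)c3CC=C(C)C)oc12 | intermediate
34 | 5-[4,6-dihydroxy-7-(2-methylbut-3-en-2-yl)-1-benzofuran-2-yl]-3-methoxy-4-(3-methylbut-2-en-1-yl)phenol (CNP0169501.0, achiral) | C=CC(C)(C)c1c(O)cc(O)c2cc(-c3cc(O)cc(OC)c3CC=C(C)C)oc12 | target

## Summary

Total step count: 18.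
Longest linear sequence: 13 steps (steps 1–8, then 14–18); the aldehyde branch (steps 9–13) is 5 steps.

### The three steps most likely to fail

Step 3 (aromatic Claisen rearrangement). The new quaternary carbon is formed between the phenol oxygen and a bulky OTIPS group, and a Cope shift to C5 or reversal could compete. The fallback sets out from 3 and skips the prenyl ether altogether. Iodination with N-iodosuccinimide in MeCN at 0 °C, ortho to the free phenol, gives 2-hydroxy-3-iodo-4,6-bis(triisopropylsilyloxy)benzaldehyde F1. A palladium-catalysed Suzuki–Miyaura coupling of F1 with prenylboronic acid pinacol ester, run with a biarylphosphine catalyst tuned for branched (γ) selectivity and K3PO4 in aqueous THF, then attaches the 1,1-dimethylallyl group through allylic transposition. The fallback comes back to the route at 7.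

Step 12 (ortho-lithiation and prenylation). The metalation site is well supported, but alkylation of the hindered arylcopper by prenyl bromide may be low-yielding or give some SN2' product. The fallback sets out from 20. The same lithiation is quenched with iodine to give N,N-diethyl-2-iodo-3-methoxy-5-(triisopropylsilyloxy)benzamide F2. A Stille coupling of F2 with tributyl(3-methylbut-2-en-1-yl)stannane (Pd(PPh3)4, LiCl, DMF, 80 °C) then makes the aryl–prenyl bond by cross-coupling instead of alkylation. The fallback comes back to the route at 24.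

Step 14 (key aldol addition). The enolate carbon sits between two ortho substituents and the aldehyde carries an ortho prenyl group, so addition may be slow or reverse (retro-aldol). The fallback sets out from 26 and replaces the aldol and oxidation pair by a crossed Claisen condensation. Pinnick oxidation of 26 gives 3-methoxy-2-(3-methylbut-2-en-1-yl)-5-(triisopropylsilyloxy)benzoic acid F3. Carbonyldiimidazole in THF converts F3 into 1-[3-methoxy-2-(3-methylbut-2-en-1-yl)-5-(triisopropylsilyloxy)benzoyl]imidazole F4. F4 is added at −78 °C to 2.2 equivalents of the lithium enolate 27 (from 15 and LDA); the irreversible acylation gives the β-keto ester directly. The fallback comes back to the route at 29, and step 15 is no longer needed.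

## Further compounds

F1 | step 3 | 2-hydroxy-3-iodo-4,6-bis(triisopropylsilyloxy)benzaldehyde | O=Cc1c(O)c(I)c(O[Si](C(C)C)(C(C)C)C(C)C)cc1O[Si](C(C)C)(C(C)C)C(C)C
F2 | step 12 | N,N-diethyl-2-iodo-3-methoxy-5-(triisopropylsilyloxy)benzamide | CCN(CC)C(=O)c1cc(O[Si](C(C)C)(C(C)C)C(C)C)cc(OC)c1I
F3 | step 14 | 3-methoxy-2-(3-methylbut-2-en-1-yl)-5-(triisopropylsilyloxy)benzoic acid | OC(=O)c1cc(O[Si](C(C)C)(C(C)C)C(C)C)cc(OC)c1CC=C(C)C
F4 | step 14 | 1-[3-methoxy-2-(3-methylbut-2-en-1-yl)-5-(triisopropylsilyloxy)benzoyl]imidazole | O=C(c1cc(O[Si](C(C)C)(C(C)C)C(C)C)cc(OC)c1CC=C(C)C)n1ccnc1
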